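**Retrosynthetic overview**
1. Kuwanon L (14) comes from its hepta-O-benzyl ether 13 by neutral transfer hydrogenolysis.
2. The cyclohexene of 13 is formed last among the rings, by an exo-selective, chiral-boron-promoted Diels–Alder reaction of 2'-hydroxychalcone 12 with the dienyl flavanone 9.
3. Key disconnection: the O1–C2 bond of the flavanone. An enantioselective oxa-Michael cyclisation of 2'-hydroxychalcone 8 closes ring C and sets C2 (S).
4. Chalcones 8 and 12 come from Claisen–Schmidt condensations; dienyl aldehyde 6 comes from 2,4-dihydroxybenzaldehyde by iodination, benzylation and a one-pot hydroboration/Suzuki coupling.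
5. Ring order: flavanone ring C first, cyclohexene second.

Assumption: the absolute sense of induction of the two chiral promoters (quinidine-derived squaramide in step 5, (R)-VANOL–boron complex in step 7) is assigned by analogy with simpler 2'-hydroxychalcones; if a trial run shows the opposite sense, the quinine-derived pseudoenantiomer or (S)-VANOL is used with no other change.

**Route**

Step 1
Reactants: 1 2,4-dihydroxybenzaldehyde
Product: 2 2,4-dihydroxy-3-iodobenzaldehyde
Conditions: I2 (1.0 equiv), NaHCO3 (1.1 equiv), H2O/THF, 0 °C to rt; recrystallise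
Reagents that add atoms: iodine, II
Why: Electrophilic iodination of the phenoxide under mildly basic aqueous conditions should favour the doubly ortho-activated C3 between the two oxygens (the selectivity that gives 2-iodoresorcinol from resorcinol), with the minor 5-iodo isomer removed by crystallisation and the regiochemistry confirmed by HMBC.

Step 2
Reactants: 2 2,4-dihydroxy-3-iodobenzaldehyde
Product: 3 2,4-bis(benzyloxy)-3-iodobenzaldehyde
Conditions: BnBr (2.5 equiv), K2CO3 (3 equiv), DMF, 60 °C
Reagents that add atoms: benzyl bromide, BrCc1ccccc1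
Why: Williamson ether synthesis in which both phenoxides are alkylated, the hydrogen-bonded 2-OH needing the mild heating, while the aldehyde and aryl iodide are inert.

Step 3
Reactants: 3 2,4-bis(benzyloxy)-3-iodobenzaldehyde, 4 2-methylbut-1-en-3-yne
Product: 6 2,4-bis(benzyloxy)-3-[(1E)-3-methylbuta-1,3-dien-1-yl]benzaldehyde, via dienyl pinacol boronate 5 (not isolated)
Conditions: 4 (1.6 equiv), pinacolborane (1.3 equiv), Cp2Zr(H)Cl (5 mol %), Et3N (10 mol %), neat, sealed, 60 °C, 16 h; strip volatiles; then 3 (1.0 equiv), Pd(OAc)2 (3 mol %), SPhos (6 mol %), K3PO4 (3 equiv), THF/H2O 10:1, 60 °C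
Reagents that add atoms: none
Why: Zirconocene-hydride-catalysed syn, anti-Markovnikov hydroboration of the terminal alkyne gives only the (E)-alkenylboronate 5 (the 1,1-disubstituted alkene is untouched, and the limiting pinacolborane is fully consumed before the aldehyde is added), and the stereoretentive Suzuki–Miyaura coupling with the di-ortho-substituted iodide 3 is enabled by the bulky biarylphosphine SPhos, fixing the (E)-diene.

Step 4
Reactants: 6 2,4-bis(benzyloxy)-3-[(1E)-3-methylbuta-1,3-dien-1-yl]benzaldehyde, 7 1-[2,4-bis(benzyloxy)-6-hydroxyphenyl]ethan-1-one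
Product: 8 (2E)-1-[2,4-bis(benzyloxy)-6-hydroxyphenyl]-3-{2,4-bis(benzyloxy)-3-[(1E)-3-methylbuta-1,3-dien-1-yl]phenyl}prop-2-en-1-one
Conditions: KOH (50% aq., 10 equiv), EtOH/THF, rt, 36 h; cold dilute HCl to pH 5
Reagents that add atoms: none
Why: Claisen–Schmidt condensation in which the enolate of 7 adds to the non-enolisable aldehyde 6 and E1cB dehydration gives the conjugated (E)-enone, which is held as its phenoxide in strong base and so is isolated uncyclised after cold acidification.

Step 5
Reactants: 8 (2E)-1-[2,4-bis(benzyloxy)-6-hydroxyphenyl]-3-{2,4-bis(benzyloxy)-3-[(1E)-3-methylbuta-1,3-dien-1-yl]phenyl}prop-2-en-1-one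
Product: 9 (2S)-5,7-bis(benzyloxy)-2-{2,4-bis(benzyloxy)-3-[(1E)-3-methylbuta-1,3-dien-1-yl]phenyl}-2,3-dihydro-4H-chromen-4-one
Conditions: 3-{[3,5-bis(trifluoromethyl)phenyl]amino}-4-{[(9R)-6'-methoxycinchonan-9-yl]amino}cyclobut-3-ene-1,2-dione (squaramide from 9-amino-9-deoxy-epi-quinidine, 10 mol %), toluene/CH2Cl2 4:1, 0.05 M, −20 °C, 72 h; cold filtration through AcOH-washed silica; recovered 8 recycled
Reagents that add atoms: none
Why: Proposed new method: a bifunctional cinchona-squaramide-catalysed, kinetically controlled enantioselective 6-endo-trig oxa-Michael cyclisation of an unactivated 2'-hydroxy-4',6'-dialkoxychalcone, in which the quinuclidine nitrogen deprotonates the 2'-OH, the two squaramide N–H bonds bind the enone carbonyl (twisted out of the plane of ring A by the 6'-benzyloxy group, which raises both phenoxide nucleophilicity and enone electrophilicity), the ion-paired phenoxide is delivered to the Si face of C-beta to form the O1–C2 bond and set (2S), and the squaramide-bound enolate is protonated by the quinuclidinium, while low temperature, a non-polar medium and the acidic quench suppress the E1cB retro-reaction that would racemise C2; the closest known reactions are the cinchona-thiourea-catalysed oxa-Michael cyclisation of activated alkylidene beta-ketoesters to flavanones and alkaloid-catalysed cyclisations of simple 2'-hydroxychalcones, neither shown on a 6'-alkoxy, electron-rich, diene-bearing chalcone.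

Step 6
Reactants: 10 1-[4-(benzyloxy)-2-hydroxyphenyl]ethan-1-one, 11 2,4-bis(benzyloxy)benzaldehyde
Product: 12 (2E)-1-[4-(benzyloxy)-2-hydroxyphenyl]-3-[2,4-bis(benzyloxy)phenyl]prop-2-en-1-one
Conditions: KOH (50% aq., 10 equiv), EtOH/THF, rt, 24 h; cold dilute HCl
Reagents that add atoms: none
Why: Claisen–Schmidt condensation of a methyl ketone enolate with a non-enolisable aldehyde, giving the (E)-2'-hydroxychalcone, which without a 6'-oxygen does not cyclise under these conditions.

Step 7
Reactants: 9 (2S)-5,7-bis(benzyloxy)-2-{2,4-bis(benzyloxy)-3-[(1E)-3-methylbuta-1,3-dien-1-yl]phenyl}-2,3-dihydro-4H-chromen-4-one, 12 (2E)-1-[4-(benzyloxy)-2-hydroxyphenyl]-3-[2,4-bis(benzyloxy)phenyl]prop-2-en-1-one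
Product: 13 (2S)-5,7-bis(benzyloxy)-2-{2,4-bis(benzyloxy)-3-[(1S,5R,6S)-6-[4-(benzyloxy)-2-hydroxybenzoyl]-5-[2,4-bis(benzyloxy)phenyl]-3-methylcyclohex-2-en-1-yl]phenyl}-2,3-dihydro-4H-chromen-4-one (hepta-O-benzyl kuwanon L, all-trans cyclohexene)
Conditions: (R)-VANOL [(R)-3,3'-diphenyl-2,2'-bi-1-naphthol] (1.5 equiv), BH3·THF (1.5 equiv), AcOH (1.5 equiv), THF, rt, 1 h, evaporate; 12 (1.5 equiv), PhCF3, rt, 1 h; then 9 (1.0 equiv), rt to 40 °C, 48 h; MeOH then aq. NaHCO3 work-up; chromatography (removes endo isomer, recovers VANOL and excess 12)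
Reagents that add atoms: none
Why: Chiral-boron-promoted asymmetric Diels–Alder reaction of a 2'-hydroxychalcone, in which 12 binds boron as a phenolate/carbonyl chelate that lowers its LUMO, the vaulted biaryl shields one enone face, and diene 9 adds with ortho/para regiochemistry through the exo transition state favoured by its twisted 2,6-dialkoxyaryl group, so the three contiguous centres (1S,5R,6S) are set all-trans under reagent control while the remote C2 centre is untouched by the base-free medium.

Step 8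
Reactants: 13 hepta-O-benzyl kuwanon L
Product: 14 kuwanon L, (2S)-2-{3-[(1S,5R,6S)-6-(2,4-dihydroxybenzoyl)-5-(2,4-dihydroxyphenyl)-3-methylcyclohex-2-en-1-yl]-2,4-dihydroxyphenyl}-5,7-dihydroxy-2,3-dihydro-4H-chromen-4-one
Conditions: 10% Pd/C, 1,4-cyclohexadiene (30 equiv), EtOAc/EtOH 1:1, rt; filter, reversed-phase chromatography (0.1% HCO2H)
Reagents that add atoms: none
Why: Catalytic transfer hydrogenolysis, in which aryl benzyl ethers are cleaved on Pd/C by hydrogen from 1,4-cyclohexadiene far faster than the hindered trisubstituted cyclohexene or the aryl ketones are reduced, and the neutral medium leaves the flavanone C2 centre and the all-trans cyclohexene unchanged.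

**Compound list**
1 | 2,4-dihydroxybenzaldehyde | O=Cc1ccc(O)cc1O | starting material
2 | 2,4-dihydroxy-3-iodobenzaldehyde | O=Cc1ccc(O)c(I)c1O | intermediate
3 | 2,4-bis(benzyloxy)-3-iodobenzaldehyde | O=Cc1ccc(OCc2ccccc2)c(I)c1OCc1ccccc1 | intermediate
4 | 2-methylbut-1-en-3-yne | C=C(C)C#C | starting material
5 | 4,4,5,5-tetramethyl-2-[(1E)-3-methylbuta-1,3-dien-1-yl]-1,3,2-dioxaborolane (not isolated) | C=C(C)/C=C/B1OC(C)(C)C(C)(C)O1 | intermediate
6 | 2,4-bis(benzyloxy)-3-[(1E)-3-methylbuta-1,3-dien-1-yl]benzaldehyde | O=Cc1ccc(OCc2ccccc2)c(/C=C/C(C)=C)c1OCc1ccccc1 | intermediate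
7 | 1-[2,4-bis(benzyloxy)-6-hydroxyphenyl]ethan-1-one | CC(=O)c1c(O)cc(OCc2ccccc2)cc1OCc1ccccc1 | starting material
8 | (2E)-1-[2,4-bis(benzyloxy)-6-hydroxyphenyl]-3-{2,4-bis(benzyloxy)-3-[(1E)-3-methylbuta-1,3-dien-1-yl]phenyl}prop-2-en-1-one | O=C(/C=C/c1ccc(OCc2ccccc2)c(/C=C/C(C)=C)c1OCc1ccccc1)c1c(O)cc(OCc2ccccc2)cc1OCc1ccccc1 | intermediate
9 | (2S)-5,7-bis(benzyloxy)-2-{2,4-bis(benzyloxy)-3-[(1E)-3-methylbuta-1,3-dien-1-yl]phenyl}-2,3-dihydro-4H-chromen-4-one | O=C1C[C@@H](c2ccc(OCc3ccccc3)c(/C=C/C(C)=C)c2OCc2ccccc2)Oc2cc(OCc3ccccc3)cc(OCc3ccccc3)c12 | intermediate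
10 | 1-[4-(benzyloxy)-2-hydroxyphenyl]ethan-1-one | CC(=O)c1ccc(OCc2ccccc2)cc1O | starting material
11 | 2,4-bis(benzyloxy)benzaldehyde | O=Cc1ccc(OCc2ccccc2)cc1OCc1ccccc1 | starting material
12 | (2E)-1-[4-(benzyloxy)-2-hydroxyphenyl]-3-[2,4-bis(benzyloxy)phenyl]prop-2-en-1-one | O=C(/C=C/c1ccc(OCc2ccccc2)cc1OCc1ccccc1)c1ccc(OCc2ccccc2)cc1O | intermediate
13 | (2S)-5,7-bis(benzyloxy)-2-{2,4-bis(benzyloxy)-3-[(1S,5R,6S)-6-[4-(benzyloxy)-2-hydroxybenzoyl]-5-[2,4-bis(benzyloxy)phenyl]-3-methylcyclohex-2-en-1-yl]phenyl}-2,3-dihydro-4H-chromen-4-one | CC1=C[C@H](c2c(OCc3ccccc3)ccc([C@@H]3CC(=O)c4c(OCc5ccccc5)cc(OCc5ccccc5)cc4O3)c2OCc2ccccc2)[C@@H](C(=O)c2ccc(OCc3ccccc3)cc2O)[C@H](c2ccc(OCc3ccccc3)cc2OCc2ccccc2)C1 | intermediate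
14 | kuwanon L, (2S)-2-{3-[(1S,5R,6S)-6-(2,4-dihydroxybenzoyl)-5-(2,4-dihydroxyphenyl)-3-methylcyclohex-2-en-1-yl]-2,4-dihydroxyphenyl}-5,7-dihydroxy-2,3-dihydro-4H-chromen-4-one | CC1=C[C@H](c2c(O)ccc([C@@H]3CC(=O)c4c(O)cc(O)cc4O3)c2O)[C@@H](C(=O)c2ccc(O)cc2O)[C@H](c2ccc(O)cc2O)C1 | target

**Step count and risk**

Total steps: 8. Longest linear sequence: 7 (steps 1, 2, 3, 4, 5, 7, 8).

Most likely to fail:

Step 5 (proposed new oxa-Michael). The risks are low rate, incomplete conversion at equilibrium and erosion of ee through the retro-reaction. The fallback uses known chemistry and replaces asymmetric catalysis by resolution. It sets out from 8: NaOAc in refluxing EtOH (classical thermodynamic oxa-Michael cyclisation) gives the racemic flavanone F1. Preparative SFC on an amylose tris(3,5-dimethylphenylcarbamate) phase then delivers 9, where the fallback rejoins the route, together with the (2R)-enantiomer F2. F2 is recycled by the same NaOAc treatment, which re-equilibrates it through chalcone 8 back to F1.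

Step 7 (Diels–Alder). The risks are exo/endo ratio, facial selectivity with a chiral diene, and Lewis-acid sensitivity of the flavanone. The fallback moves the cycloaddition ahead of flavanone construction so that it runs on an achiral, simpler diene, the closest case to the known chiral-boron reactions. It sets out from 6 and 12: the same (R)-VANOL–boron conditions give the adduct aldehyde F3, whose exo and endo isomers are separated at this small stage. Claisen–Schmidt condensation of F3 with 7 (KOH, EtOH/THF) gives the late-stage chalcone F4. The squaramide-catalysed oxa-Michael cyclisation of step 5, now catalyst-controlled and diastereoselective, closes the flavanone and rejoins the route at 13. Any C2 epimer formed here is a diastereomer and is removed on silica.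

Step 8 (global debenzylation). The risks are reduction of the cyclohexene, hydrogenolysis of the benzylic C2–O bond, and incomplete cleavage of seven ethers. The fallback abandons reductive cleavage for Lewis-acid dealkylation with a cation scavenger. It sets out from 13: BCl3 (1 M in CH2Cl2, 10 equiv) and pentamethylbenzene (20 equiv) in CH2Cl2 at −78 °C for 30 min, quenched with MeOH/CHCl3 at −78 °C, give 14 directly, so no hydrogenation catalyst touches the alkene.

**Further compounds**
F1 | step 5 | racemic 5,7-bis(benzyloxy)-2-{2,4-bis(benzyloxy)-3-[(1E)-3-methylbuta-1,3-dien-1-yl]phenyl}-2,3-dihydro-4H-chromen-4-one | O=C1CC(c2ccc(OCc3ccccc3)c(/C=C/C(C)=C)c2OCc2ccccc2)Oc2cc(OCc3ccccc3)cc(OCc3ccccc3)c12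
F2 | step 5 | (2R)-5,7-bis(benzyloxy)-2-{2,4-bis(benzyloxy)-3-[(1E)-3-methylbuta-1,3-dien-1-yl]phenyl}-2,3-dihydro-4H-chromen-4-one | O=C1C[C@H](c2ccc(OCc3ccccc3)c(/C=C/C(C)=C)c2OCc2ccccc2)Oc2cc(OCc3ccccc3)cc(OCc3ccccc3)c12
F3 | step 7 | 2,4-bis(benzyloxy)-3-{(1S,5R,6S)-6-[4-(benzyloxy)-2-hydroxybenzoyl]-5-[2,4-bis(benzyloxy)phenyl]-3-methylcyclohex-2-en-1-yl}benzaldehyde | CC1=C[C@H](c2c(OCc3ccccc3)ccc(C=O)c2OCc2ccccc2)[C@@H](C(=O)c2ccc(OCc3ccccc3)cc2O)[C@H](c2ccc(OCc3ccccc3)cc2OCc2ccccc2)C1
F4 | step 7 | (2E)-1-[2,4-bis(benzyloxy)-6-hydroxyphenyl]-3-{2,4-bis(benzyloxy)-3-[(1S,5R,6S)-6-[4-(benzyloxy)-2-hydroxybenzoyl]-5-[2,4-bis(benzyloxy)phenyl]-3-methylcyclohex-2-en-1-yl]phenyl}prop-2-en-1-one | CC1=C[C@H](c2c(OCc3ccccc3)ccc(/C=C/C(=O)c3c(O)cc(OCc4ccccc4)cc3OCc3ccccc3)c2OCc2ccccc2)[C@@H](C(=O)c2ccc(OCc3ccccc3)cc2O)[C@H](c2ccc(OCc3ccccc3)cc2OCc2ccccc2)C1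
F0 | step 8 | none | none
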